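C1 (quaternary; C7 methyl, Z‑C8=C9 chlorovinyl), C2H2, C3 (Br, C10H2Br), C4HCl, C5H2, C6HCl. The strategy rests on the vicinal dibromide C3(Br)–C10H2Br beside the C4 chloride on the cyclohexane ring, read as the Br2 adduct of an exocyclic C3=C10 alkene next to a C4 carbinol.
Endgame: Br2 across C3=C10 (last); C4–Cl from the allylic β‑alcohol and C6–Cl from the β‑alcohol, each by SN2 inversion (C6 first, at the hydroxy aldehyde stage); Z‑C8=C9 by Wittig chloromethylenation of the C8 aldehyde.
Key disconnection C3–C4: nickel‑catalysed reductive cyclization of the terminal alkyne C3≡C10 onto the C4 aldehyde with Et3SiH closes the carbocycle (ring A) and gives the C4 silyl ether beside the C3=C10 methylidene. A p‑methoxybenzylidene acetal across C6–O and C8–O (1,3‑dioxane, ring B) locks the chair and fixes C4 cis to C6–O.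
The ynal is built on an open chain: Evans propionate aldol (C6 carbinol; C7–C1–C8 from the imide, C4–C6 from the silyloxypropanal), then Fráter–Seebach propargylation (C2–C3–C10), which creates quaternary C1 anti to the C6 hydroxyl.
Ring order: ring B (temporary acetal, step 5), then ring A (step 8); ring B is opened reductively in step 9 to tell C8–OH from C6–OPMB.
Key step: step 8

Remark: the locants C1–C10 above are used for every intermediate, β is the ring face of the C7 methyl and α the face of C8; compounds 1 and 2 and all reagents named are taken as commercial.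

Step 1
Reactants: 1 (S)-4-benzyl-3-propanoyl-1,3-oxazolidin-2-one; 2 3-[(tert-butyldimethylsilyl)oxy]propanal
Product: 3 (S)-4-benzyl-3-[(2S,3R)-5-[(tert-butyldimethylsilyl)oxy]-3-hydroxy-2-methylpentanoyl]-1,3-oxazolidin-2-one
Conditions: Bu2BOTf, i-Pr2NEt, CH2Cl2, −78 to 0 °C; then 2, −78 to 0 °C; H2O2, MeOH, pH 7 buffer
Reagents that add atoms: none
Why: Evans syn-aldol reaction, in which the Z-boron enolate of the (S)-benzyl imide adds to the aldehyde through a closed chair transition state on the enolate face away from the benzyl group, setting C6 as the (R)-carbinol (the C1 centre formed here is erased in step 3).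

Step 2
Reactants: 3
Product: 4 methyl (2S,3R)-5-[(tert-butyldimethylsilyl)oxy]-3-hydroxy-2-methylpentanoate
Conditions: MeMgBr, MeOH, CH2Cl2, 0 °C
Reagents that add atoms: methanol, CO
Why: Transesterification of the N-acyl oxazolidinone with MeOMgBr cleaves the exocyclic imide carbonyl under conditions too mild for retro-aldol cleavage or loss of the silyl ether, and frees the ester that step 3 needs.

Step 3
Reactants: 4
Product: 5 methyl (2R,3R)-5-[(tert-butyldimethylsilyl)oxy]-3-hydroxy-2-methyl-2-[3-(trimethylsilyl)prop-2-yn-1-yl]pentanoate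
Conditions: LiN(i-Pr)2 (2.3 equiv), THF, −78 to −20 °C; then BrCH2C≡CSiMe3, DMPU, −78 to −10 °C
Reagents that add atoms: 3-bromo-1-(trimethylsilyl)prop-1-yne, C[Si](C)(C)C#CCBr
Why: Fráter–Seebach alkylation, in which the chelated lithium alkoxide–enolate of 4 (the same dianion from either C1 epimer) is alkylated on the face away from the C5 chain on C6, so that the propargyl group ends anti and the C7 methyl syn to the C6 oxygen at the new quaternary C1.

Step 4
Reactants: 5
Product: 6 (2S,3R)-5-[(tert-butyldimethylsilyl)oxy]-2-methyl-2-[3-(trimethylsilyl)prop-2-yn-1-yl]pentane-1,3-diol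
Conditions: LiAlH4, THF, 0 °C to rt
Reagents that add atoms: none
Why: Hydride reduction of the hindered ester to the primary alcohol gives the C6,C8 1,3-diol, and the silyl ether, the silylalkyne and both stereocentres are untouched by LiAlH4 at this temperature.

Step 5
Reactants: 6
Product: 7 tert-butyl{2-[(2S,4R,5S)-2-(4-methoxyphenyl)-5-methyl-5-[3-(trimethylsilyl)prop-2-yn-1-yl]-1,3-dioxan-4-yl]ethoxy}dimethylsilane
Conditions: 4-MeOC6H4CH(OMe)2, PPTS (cat.), CH2Cl2, rt
Reagents that add atoms: 4-methoxybenzaldehyde dimethyl acetal, COc1ccc(cc1)C(OC)OC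
Why: Acid-catalysed transacetalization under thermodynamic control closes the 1,3-dioxane (ring B) with the aryl group and the C6 side chain equatorial and the C7 methyl axial, which creates the acetal centre as one epimer and ties C6–O to C8–O for the key step.

Step 6
Reactants: 7
Product: 8 2-[(2S,4R,5S)-2-(4-methoxyphenyl)-5-methyl-5-(prop-2-yn-1-yl)-1,3-dioxan-4-yl]ethan-1-ol
Conditions: Bu4NF (2.5 equiv), THF, 0 °C to rt
Reagents that add atoms: none
Why: Fluoride-mediated desilylation removes the primary TBS ether and the alkynyl TMS group in one operation, while the acetal is inert to Bu4NF.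

Step 7
Reactants: 8
Product: 9 2-[(2S,4R,5S)-2-(4-methoxyphenyl)-5-methyl-5-(prop-2-yn-1-yl)-1,3-dioxan-4-yl]acetaldehyde
Conditions: Dess–Martin periodinane, NaHCO3, CH2Cl2, 0 °C to rt
Reagents that add atoms: none
Why: Dess–Martin oxidation of the primary alcohol to the C4 aldehyde under buffered, non-basic conditions avoids β-elimination of the acetal oxygen and leaves the terminal alkyne alone.

Step 8
Reactants: 9
Product: 10 triethyl{[(2S,4aS,7S,8aR)-2-(4-methoxyphenyl)-4a-methyl-6-methylidenehexahydro-4H-1,3-benzodioxin-7-yl]oxy}silane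
Conditions: Ni(cod)2 (10 mol %), PBu3 (20 mol %), Et3SiH (5 equiv), THF, 0 °C to rt, slow addition of 9
Reagents that add atoms: triethylsilane, CC[SiH](CC)CC
Why: Zerovalent nickel binds the alkyne and the aldehyde of 9 and couples them oxidatively to an oxanickelacyclopentene (Ni–C10=C3–C4–O), σ-bond metathesis of its Ni–O bond with Et3SiH gives the C4–O–SiEt3 bond and an alkenylnickel hydride, and C–H reductive elimination releases 10 and the catalyst. The closest known reaction type is the nickel/phosphine/trialkylsilane reductive cyclization of ynals to cyclic allylic silyl ethers that carry an exocyclic alkene. Ring A closes in the 6-exo-dig mode (C3–C4 bond), the only mode the three-atom tether allows, since the endo mode would need an E-cycloheptene. The new C4 stereocentre is controlled by ring B: the trans-fused 2-aryl-1,3-dioxane holds C6–O and C1–C8 equatorial and the C7 methyl axial on the forming chair, and the flat metallacycle needs the C4–O bond near the plane of C3=C10, that is equatorial, which places it cis to C6–O and to C7. The step needs this 4,6-cis selectivity and chemoselectivity for cyclization over alkyne oligomerization and aldehyde hydrosilylation; the acetal lock secures the first, slow addition of 9 to catalyst and silane the second.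

Step 9
Reactants: 10
Product: 11 {(1S,2R,4S)-2-[(4-methoxybenzyl)oxy]-1-methyl-5-methylidene-4-[(triethylsilyl)oxy]cyclohexyl}methanol
Conditions: i-Bu2AlH (4 equiv), CH2Cl2, −78 to 0 °C
Reagents that add atoms: none
Why: Regioselective reductive opening of the p-methoxybenzylidene acetal, in which aluminium coordinates the less hindered primary oxygen on C8, that C–O bond breaks and hydride reduces the oxocarbenium ion, so the PMB group stays on the secondary C6 oxygen and C8–OH is set free.

Step 10
Reactants: 11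
Product: 12 (1R,2R,4S)-2-[(4-methoxybenzyl)oxy]-1-methyl-5-methylidene-4-[(triethylsilyl)oxy]cyclohexane-1-carbaldehyde
Conditions: Dess–Martin periodinane, NaHCO3, CH2Cl2, 0 °C to rt
Reagents that add atoms: none
Why: Dess–Martin oxidation gives the non-enolizable α-quaternary C8 aldehyde, whose C1 centre cannot epimerize.

Step 11
Reactants: 12
Product: 13 (1R,2R,4S)-2-hydroxy-1-methyl-5-methylidene-4-[(triethylsilyl)oxy]cyclohexane-1-carbaldehyde
Conditions: DDQ, CH2Cl2/pH 7 buffer, 0 °C
Reagents that add atoms: none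
Why: Oxidative PMB cleavage by DDQ (benzylic hydride abstraction, then hydrolysis of the oxocarbenium ion) is selective over the allylic TES ether and the alkene under buffered conditions, and the neutral medium does not trigger retro-aldol opening of the hydroxy aldehyde.

Step 12
Reactants: 13
Product: 15 (1S,2S,4S)-2-chloro-1-methyl-5-methylidene-4-[(triethylsilyl)oxy]cyclohexane-1-carbaldehyde, via C6 triflate 14 (not isolated)
Conditions: Tf2O, pyridine, CH2Cl2, −40 °C; then Bu4NCl, 0 °C to rt
Reagents that add atoms: trifluoromethanesulfonic anhydride (triflyl group of 14), FC(F)(F)S(=O)(=O)OS(=O)(=O)C(F)(F)F; tetrabutylammonium chloride, CCCC[N+](CCCC)(CCCC)CCCC.[Cl-]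
Why: Sulfonate displacement, in which triflation of C6–OH and SN2 attack of chloride invert C6 from β-oxygen to α-chlorine, while the small, electron-withdrawing formyl group on C1 is kept there to disfavour ionization and 1,2-shifts at this neopentylic centre, which cannot eliminate toward C1.

Step 13
Reactants: 15
Product: 16 {[(1S,4S,5S)-5-chloro-4-[(Z)-2-chloroethenyl]-4-methyl-2-methylidenecyclohexyl]oxy}triethylsilane
Conditions: ClCH2PPh3Cl (1.6 equiv), NaN(SiMe3)2 (1.5 equiv), THF, −78 °C; then 15, −78 °C to rt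
Reagents that add atoms: (chloromethyl)triphenylphosphonium chloride, ClC[P+](c1ccccc1)(c1ccccc1)c1ccccc1.[Cl-]
Why: Wittig reaction with the non-stabilized ylide Ph3P=CHCl under kinetic, low-temperature conditions should favour the Z-chloroalkene through the cis-oxaphosphetane, and the aldehyde has no α-hydrogen, so the base can neither epimerize C1 nor eliminate next to the carbonyl.

Step 14
Reactants: 16
Product: 17 (1S,4S,5S)-5-chloro-4-[(Z)-2-chloroethenyl]-4-methyl-2-methylidenecyclohexan-1-ol
Conditions: PPTS (cat.), MeOH/CH2Cl2, 0 °C to rt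
Reagents that add atoms: none
Why: Mild acid-catalysed methanolysis removes the TES ether without ionizing the allylic alcohol or touching the alkyl and alkenyl chlorides.

Step 15
Reactants: 17
Product: 18 (1S,2S,5R)-1,5-dichloro-2-[(Z)-2-chloroethenyl]-2-methyl-4-methylidenecyclohexane
Conditions: PPh3, Cl3CC(O)CCl3, CH2Cl2, 0 °C
Reagents that add atoms: hexachloroacetone, ClC(Cl)(Cl)C(=O)C(Cl)(Cl)Cl
Why: Appel-type redox-condensation chlorination of the allylic alcohol, in which SN2 collapse of the alkoxyphosphonium chloride ion pair inverts C4 to the α-chloride under conditions chosen to avoid allylic transposition to C10.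

Step 16
Reactants: 18
Product: 19 (1R,2S,4S,5S)-2-bromo-2-(bromomethyl)-1,5-dichloro-4-[(Z)-2-chloroethenyl]-4-methylcyclohexane
Conditions: Br2 (1.0 equiv), CH2Cl2, −78 °C, dark
Reagents that add atoms: bromine, BrBr
Why: Electrophilic anti addition of bromine to the 1,1-disubstituted C3=C10 alkene, far more nucleophilic than the chlorovinyl group, in which bromide opens the bromonium ion at tertiary C3 along the axial trajectory of the chair that has both ring chlorides equatorial, making C3–Br axial and cis to C4–Cl and placing C10H2Br equatorial as in the target.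

Compound list
1 | (S)-4-benzyl-3-propanoyl-1,3-oxazolidin-2-one | CCC(=O)N1[C@@H](Cc2ccccc2)COC1=O | starting material
2 | 3-[(tert-butyldimethylsilyl)oxy]propanal | O=CCCO[Si](C)(C)C(C)(C)C | starting material
3 | (S)-4-benzyl-3-[(2S,3R)-5-[(tert-butyldimethylsilyl)oxy]-3-hydroxy-2-methylpentanoyl]-1,3-oxazolidin-2-one | CC(C)(C)[Si](C)(C)OCC[C@@H](O)[C@H](C)C(=O)N1[C@@H](Cc2ccccc2)COC1=O | intermediate
4 | methyl (2S,3R)-5-[(tert-butyldimethylsilyl)oxy]-3-hydroxy-2-methylpentanoate | COC(=O)[C@@H](C)[C@H](O)CCO[Si](C)(C)C(C)(C)C | intermediate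
5 | methyl (2R,3R)-5-[(tert-butyldimethylsilyl)oxy]-3-hydroxy-2-methyl-2-[3-(trimethylsilyl)prop-2-yn-1-yl]pentanoate | COC(=O)[C@](C)(CC#C[Si](C)(C)C)[C@H](O)CCO[Si](C)(C)C(C)(C)C | intermediate
6 | (2S,3R)-5-[(tert-butyldimethylsilyl)oxy]-2-methyl-2-[3-(trimethylsilyl)prop-2-yn-1-yl]pentane-1,3-diol | OC[C@](C)(CC#C[Si](C)(C)C)[C@H](O)CCO[Si](C)(C)C(C)(C)C | intermediate
7 | tert-butyl{2-[(2S,4R,5S)-2-(4-methoxyphenyl)-5-methyl-5-[3-(trimethylsilyl)prop-2-yn-1-yl]-1,3-dioxan-4-yl]ethoxy}dimethylsilane | COc1ccc(cc1)[C@H]1OC[C@](C)(CC#C[Si](C)(C)C)[C@@H](CCO[Si](C)(C)C(C)(C)C)O1 | intermediate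
8 | 2-[(2S,4R,5S)-2-(4-methoxyphenyl)-5-methyl-5-(prop-2-yn-1-yl)-1,3-dioxan-4-yl]ethan-1-ol | COc1ccc(cc1)[C@H]1OC[C@](C)(CC#C)[C@@H](CCO)O1 | intermediate
9 | 2-[(2S,4R,5S)-2-(4-methoxyphenyl)-5-methyl-5-(prop-2-yn-1-yl)-1,3-dioxan-4-yl]acetaldehyde | COc1ccc(cc1)[C@H]1OC[C@](C)(CC#C)[C@@H](CC=O)O1 | intermediate
10 | triethyl{[(2S,4aS,7S,8aR)-2-(4-methoxyphenyl)-4a-methyl-6-methylidenehexahydro-4H-1,3-benzodioxin-7-yl]oxy}silane | COc1ccc(cc1)[C@H]1OC[C@]2(C)CC(=C)[C@@H](O[Si](CC)(CC)CC)C[C@H]2O1 | intermediate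
11 | {(1S,2R,4S)-2-[(4-methoxybenzyl)oxy]-1-methyl-5-methylidene-4-[(triethylsilyl)oxy]cyclohexyl}methanol | OC[C@]1(C)CC(=C)[C@@H](O[Si](CC)(CC)CC)C[C@H]1OCc1ccc(OC)cc1 | intermediate
12 | (1R,2R,4S)-2-[(4-methoxybenzyl)oxy]-1-methyl-5-methylidene-4-[(triethylsilyl)oxy]cyclohexane-1-carbaldehyde | O=C[C@]1(C)CC(=C)[C@@H](O[Si](CC)(CC)CC)C[C@H]1OCc1ccc(OC)cc1 | intermediate
13 | (1R,2R,4S)-2-hydroxy-1-methyl-5-methylidene-4-[(triethylsilyl)oxy]cyclohexane-1-carbaldehyde | O=C[C@]1(C)CC(=C)[C@@H](O[Si](CC)(CC)CC)C[C@H]1O | intermediate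
14 | (1R,2R,5S)-2-formyl-2-methyl-4-methylidene-5-[(triethylsilyl)oxy]cyclohexyl trifluoromethanesulfonate | O=C[C@]1(C)CC(=C)[C@@H](O[Si](CC)(CC)CC)C[C@H]1OS(=O)(=O)C(F)(F)F | intermediate
15 | (1S,2S,4S)-2-chloro-1-methyl-5-methylidene-4-[(triethylsilyl)oxy]cyclohexane-1-carbaldehyde | O=C[C@]1(C)CC(=C)[C@@H](O[Si](CC)(CC)CC)C[C@@H]1Cl | intermediate
16 | {[(1S,4S,5S)-5-chloro-4-[(Z)-2-chloroethenyl]-4-methyl-2-methylidenecyclohexyl]oxy}triethylsilane | Cl/C=C\[C@]1(C)CC(=C)[C@@H](O[Si](CC)(CC)CC)C[C@@H]1Cl | intermediate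
17 | (1S,4S,5S)-5-chloro-4-[(Z)-2-chloroethenyl]-4-methyl-2-methylidenecyclohexan-1-ol | Cl/C=C\[C@]1(C)CC(=C)[C@@H](O)C[C@@H]1Cl | intermediate
18 | (1S,2S,5R)-1,5-dichloro-2-[(Z)-2-chloroethenyl]-2-methyl-4-methylidenecyclohexane | Cl/C=C\[C@]1(C)CC(=C)[C@H](Cl)C[C@@H]1Cl | intermediate
19 | (1R,2S,4S,5S)-2-bromo-2-(bromomethyl)-1,5-dichloro-4-[(Z)-2-chloroethenyl]-4-methylcyclohexane (CNP0497262.2) | C[C@@]1(/C=C\Cl)C[C@@](Br)(CBr)[C@H](Cl)C[C@@H]1Cl | target

Total step count: 16. Longest linear sequence: 16 steps (1 or 2 to 19).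

Steps most likely to fail

1. Step 12. The displacement at C6 is neopentylic: chloride attack may be outrun by loss of triflic acid toward C5 or by ionization with ring contraction, or may not occur at all. The fallback sets out from 12 and comes back at 16. It moves the displacement behind the olefination and runs it as a redox condensation instead of a sulfonate displacement. Wittig chloromethylenation of 12 under the conditions of step 13 should give {[(1S,4S,5R)-4-[(Z)-2-chloroethenyl]-5-[(4-methoxybenzyl)oxy]-4-methyl-2-methylidenecyclohexyl]oxy}triethylsilane F1. DDQ in CH2Cl2/pH 7 buffer should then give (1R,2S,5S)-2-[(Z)-2-chloroethenyl]-2-methyl-4-methylidene-5-[(triethylsilyl)oxy]cyclohexan-1-ol F2. Appel chlorination (PPh3, CCl4, 70 °C) should convert F2 into 16 with inversion through an alkoxyphosphonium chloride ion pair, a non-ionizing path chosen to avoid skeletal rearrangement at the neopentylic centre.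

2. Step 16. Bromide capture at C3 may show poor facial selectivity, because the axial chlorovinyl group on C1 shields the α-axial trajectory; slow bromination of the chlorovinyl group may also compete. The fallback sets out from 18 and comes back at 19. mCPBA (CH2Cl2, NaHCO3) should epoxidize C3=C10 from the open β face to give (3S,4R,6S,7S)-4,6-dichloro-7-[(Z)-2-chloroethenyl]-7-methyl-1-oxaspiro[2.5]octane F4, so the face is fixed in an irreversible step. HBr (Et2O, −40 °C) should open the epoxide at tertiary C3 with inversion to [(1R,2R,4S,5S)-1-bromo-2,4-dichloro-5-[(Z)-2-chloroethenyl]-5-methylcyclohexyl]methanol F5. Appel bromination of the primary alcohol (CBr4, PPh3, CH2Cl2, 0 °C) should give 19.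

3. Step 13. Halomethylene ylides often give modest Z/E selectivity, and the isomers may be hard to separate. The fallback sets out from 15 and comes back at 16. Stork–Zhao olefination (ICH2PPh3I, NaN(SiMe3)2, THF/DMPU, −78 °C) should give {[(1S,4S,5S)-5-chloro-4-[(Z)-2-iodoethenyl]-4-methyl-2-methylidenecyclohexyl]oxy}triethylsilane F3 with high Z selectivity. Iodine–lithium exchange (t-BuLi, 2 equiv, Et2O, −78 °C) and quenching of the configurationally stable alkenyllithium with C2Cl6 should give 16 with retention of the alkene geometry.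

Further compounds
F1 | step 12 | {[(1S,4S,5R)-4-[(Z)-2-chloroethenyl]-5-[(4-methoxybenzyl)oxy]-4-methyl-2-methylidenecyclohexyl]oxy}triethylsilane | Cl/C=C\[C@]1(C)CC(=C)[C@@H](O[Si](CC)(CC)CC)C[C@H]1OCc1ccc(OC)cc1
F2 | step 12 | (1R,2S,5S)-2-[(Z)-2-chloroethenyl]-2-methyl-4-methylidene-5-[(triethylsilyl)oxy]cyclohexan-1-ol | Cl/C=C\[C@]1(C)CC(=C)[C@@H](O[Si](CC)(CC)CC)C[C@H]1O
F3 | step 13 | {[(1S,4S,5S)-5-chloro-4-[(Z)-2-iodoethenyl]-4-methyl-2-methylidenecyclohexyl]oxy}triethylsilane | I/C=C\[C@]1(C)CC(=C)[C@@H](O[Si](CC)(CC)CC)C[C@@H]1Cl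
F4 | step 16 | (3S,4R,6S,7S)-4,6-dichloro-7-[(Z)-2-chloroethenyl]-7-methyl-1-oxaspiro[2.5]octane | Cl/C=C\[C@]1(C)C[C@]2(CO2)[C@H](Cl)C[C@@H]1Cl
F5 | step 16 | [(1R,2R,4S,5S)-1-bromo-2,4-dichloro-5-[(Z)-2-chloroethenyl]-5-methylcyclohexyl]methanol | Cl/C=C\[C@]1(C)C[C@@](Br)(CO)[C@H](Cl)C[C@@H]1Cl
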